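**Retrosynthetic overview**
- The target is cut back to a bis(3-aryl-3-hydroxyoxindole). Both indole rings come from it in the last step by global lactam reduction, dehydrative aromatisation and desilylation.
- Key disconnection: the two aryl–C3 bonds. Indole C3 is naturally nucleophilic; here it is used as an electrophile, as the C3 ketone of an isatin (an indol-3-yl cation, a2 or enolonium-type equivalent). It is attacked by the lithiated carbon of tetramethoxybenzene, itself a naturally nucleophilic arene carbon, twice in one flask.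
- Three fragments, one step each: 1,4-dibromo-2,3,5,6-tetramethoxybenzene (bromination), O-silylated 5-hydroxyisatin (silylation), 6-prenylisatin (Stille coupling of 6-bromoisatin).
- Ring order: no ring is built. The central benzene ring and both benzo-fused lactams are bought; the two pyrrole rings are aromatised together at the end.

Assumption: the target has no stereocentre and no desymmetrised biaryl axis (both ortho positions of the central ring carry OMe), so it is achiral and needs no enantiocontrol; the four starting materials 1, 2, 4 and 6 are taken as purchasable.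

**Step 1**
Reactants: 1 6-bromo-1H-indole-2,3-dione (6-bromoisatin); 2 tributyl(3-methylbut-2-en-1-yl)stannane
Product: 3 6-(3-methylbut-2-en-1-yl)-1H-indole-2,3-dione
Conditions: Pd(PPh3)4 (5 mol%), DMF, 90 °C
Reagents that add atoms: none
Why: Migita–Kosugi–Stille coupling, in which zerovalent palladium inserts into the C6–Br bond (activated para to the keto-bearing carbon), the allylstannane transmetalates and reductive elimination at the unsubstituted allyl terminus gives the linear prenyl arene under neutral conditions that leave the isatin N–H and keto-lactam intact.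

**Step 2**
Reactants: 4 1,2,4,5-tetramethoxybenzene
Product: 5 1,4-dibromo-2,3,5,6-tetramethoxybenzene
Conditions: Br2 (2.1 equiv), CH2Cl2, 0 → 23 °C
Reagents that add atoms: bromine, BrBr
Why: Electrophilic aromatic substitution (SEAr) at the only two free positions, each flanked by two methoxy groups, so the double bromination is regiochemically unambiguous.

**Step 3**
Reactants: 6 5-hydroxy-1H-indole-2,3-dione (5-hydroxyisatin)
Product: 7 5-[(tert-butyldimethylsilyl)oxy]-1H-indole-2,3-dione
Conditions: TBSCl (1.1 equiv), imidazole (2.2 equiv), DMF, 0 → 23 °C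
Reagents that add atoms: tert-butyldimethylsilyl chloride, CC(C)(C)[Si](C)(C)Cl
Why: Imidazole-mediated silylation of the phenol (Corey protocol), where any N-silyl lactam is hydrolysed on aqueous work-up, so only the aryl silyl ether remains to mask the acidic O–H for the organolithium step.

**Step 4 (key step)**
Reactants: 5 1,4-dibromo-2,3,5,6-tetramethoxybenzene; 7 5-[(tert-butyldimethylsilyl)oxy]-1H-indole-2,3-dione; 3 6-(3-methylbut-2-en-1-yl)-1H-indole-2,3-dione
Product: 13 5-[(tert-butyldimethylsilyl)oxy]-3-hydroxy-3-{4-[3-hydroxy-6-(3-methylbut-2-en-1-yl)-2-oxoindolin-3-yl]-2,3,5,6-tetramethoxyphenyl}indolin-2-one (diastereomer mixture; each racemic), via sodium silyloxyisatinide 8 (not isolated), via bromoaryllithium 9 (not isolated), via mono-adduct dianion salt 10 (not isolated), via lithiated mono-adduct 11 (not isolated), via sodium prenylisatinide 12 (not isolated)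
Conditions: a) 7, NaH (1.0 equiv), THF, 0 °C; b) 5, n-BuLi (1.0 equiv), THF, −78 °C, 20 min, then suspension from a), −78 → −30 °C; c) n-BuLi (1.1 equiv), −78 °C, 20 min; d) 3 pre-treated with NaH (1.0 equiv, THF, 0 °C), 1.2 equiv, −78 → −20 °C; e) aq. NH4Cl, −20 °C
Reagents that add atoms: none
Why: Proposed new method: iterative bromine–lithium exchange and 1,2-addition in one flask, in which the C3 keto group of each N-sodio isatin acts as an indol-3-yl cation (a2, enolonium-type) equivalent so that the naturally nucleophilic indole C3 is joined to the naturally nucleophilic carbon of the electron-rich arene; exchange on the 2,6-dimethoxyaryl bromide at −78 °C is far faster than attack of n-BuLi on amidate, alkoxide or silyl ether, the first adduct is already fully deprotonated (N–Na, O–Li) and so needs no protection before the second exchange, the closest known reactions are the addition of aryl Grignard or aryllithium reagents to N-metalated isatins (dioxindole synthesis) and the mono-exchange of 1,4-dibromoarenes, and the two new stereocentres form without control because both are erased in step 5.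

**Step 5**
Reactants: 13 5-[(tert-butyldimethylsilyl)oxy]-3-hydroxy-3-{4-[3-hydroxy-6-(3-methylbut-2-en-1-yl)-2-oxoindolin-3-yl]-2,3,5,6-tetramethoxyphenyl}indolin-2-one
Product: 16 3-{2,3,5,6-tetramethoxy-4-[6-(3-methylbut-2-en-1-yl)-1H-indol-3-yl]phenyl}-1H-indol-5-ol (target), via bis(indolin-3-ol) 14 (not isolated), via silyl ether of the target 15 (not isolated)
Conditions: LiAlH4 (10 equiv), THF, 0 → 65 °C, 6 h; Na2SO4·10H2O quench, filter; crude in THF: AcOH (5 equiv), 23 → 40 °C, then Bu4NF (1.5 equiv), 0 → 23 °C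
Reagents that add atoms: none
Why: Hydride reduction of dioxindoles (3-hydroxyoxindoles) to indoles, in which LiAlH4 takes each lactam carbonyl through the 3H-indol-3-olate imine to the 3-hydroxyindoline 14, acid-promoted dehydration (E1, driven by aromatisation) forms both indole rings and destroys both stereocentres, the isolated trisubstituted alkene and the aryl methyl ethers are inert to LiAlH4, and buffered fluoride finally cleaves the aryl O–Si bond.

**Compound list**
1 | 6-bromo-1H-indole-2,3-dione (6-bromoisatin) | O=C1Nc2cc(Br)ccc2C1=O | starting material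
2 | tributyl(3-methylbut-2-en-1-yl)stannane | CCCC[Sn](CCCC)(CCCC)CC=C(C)C | starting material
3 | 6-(3-methylbut-2-en-1-yl)-1H-indole-2,3-dione | O=C1Nc2cc(CC=C(C)C)ccc2C1=O | intermediate
4 | 1,2,4,5-tetramethoxybenzene | COc1cc(OC)c(OC)cc1OC | starting material
5 | 1,4-dibromo-2,3,5,6-tetramethoxybenzene | COc1c(Br)c(OC)c(OC)c(Br)c1OC | intermediate
6 | 5-hydroxy-1H-indole-2,3-dione (5-hydroxyisatin) | O=C1Nc2ccc(O)cc2C1=O | starting material
7 | 5-[(tert-butyldimethylsilyl)oxy]-1H-indole-2,3-dione | CC(C)(C)[Si](C)(C)Oc1ccc2NC(=O)C(=O)c2c1 | intermediate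
8 | sodium 5-[(tert-butyldimethylsilyl)oxy]-2,3-dioxoindolin-1-ide (formed in the flask) | [Na+].CC(C)(C)[Si](C)(C)Oc1ccc2[N-]C(=O)C(=O)c2c1 | intermediate
9 | (4-bromo-2,3,5,6-tetramethoxyphenyl)lithium (formed in the flask) | [Li]c1c(OC)c(OC)c(Br)c(OC)c1OC | intermediate
10 | N-sodio O-lithio salt of 3-(4-bromo-2,3,5,6-tetramethoxyphenyl)-5-[(tert-butyldimethylsilyl)oxy]-3-hydroxyindolin-2-one, racemic (formed in the flask) | [Li+].[Na+].COc1c(OC)c(C2([O-])C(=O)[N-]c3ccc(O[Si](C)(C)C(C)(C)C)cc23)c(OC)c(OC)c1Br | intermediate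
11 | 4-lithio analogue of 10 (bromine replaced by lithium), racemic (formed in the flask) | [Li+].[Na+].COc1c(OC)c(C2([O-])C(=O)[N-]c3ccc(O[Si](C)(C)C(C)(C)C)cc23)c(OC)c(OC)c1[Li] | intermediate
12 | sodium 6-(3-methylbut-2-en-1-yl)-2,3-dioxoindolin-1-ide (formed in the flask) | [Na+].O=C1[N-]c2cc(CC=C(C)C)ccc2C1=O | intermediate
13 | 5-[(tert-butyldimethylsilyl)oxy]-3-hydroxy-3-{4-[3-hydroxy-6-(3-methylbut-2-en-1-yl)-2-oxoindolin-3-yl]-2,3,5,6-tetramethoxyphenyl}indolin-2-one, mixture of both racemic diastereomers (stereocentres transient, none drawn) | COc1c(OC)c(C2(O)C(=O)Nc3ccc(O[Si](C)(C)C(C)(C)C)cc23)c(OC)c(OC)c1C1(O)C(=O)Nc2cc(CC=C(C)C)ccc12 | intermediate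
14 | 5-[(tert-butyldimethylsilyl)oxy]-3-{4-[3-hydroxy-6-(3-methylbut-2-en-1-yl)indolin-3-yl]-2,3,5,6-tetramethoxyphenyl}indolin-3-ol, diastereomer mixture (formed in the flask) | COc1c(OC)c(C2(O)CNc3ccc(O[Si](C)(C)C(C)(C)C)cc23)c(OC)c(OC)c1C1(O)CNc2cc(CC=C(C)C)ccc12 | intermediate
15 | 5-[(tert-butyldimethylsilyl)oxy]-3-{2,3,5,6-tetramethoxy-4-[6-(3-methylbut-2-en-1-yl)-1H-indol-3-yl]phenyl}-1H-indole (formed in the flask) | COc1c(OC)c(-c2c[nH]c3ccc(O[Si](C)(C)C(C)(C)C)cc23)c(OC)c(OC)c1-c1c[nH]c2cc(CC=C(C)C)ccc12 | intermediate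
16 | 3-{2,3,5,6-tetramethoxy-4-[6-(3-methylbut-2-en-1-yl)-1H-indol-3-yl]phenyl}-1H-indol-5-ol (achiral) | COc1c(OC)c(-c2c[nH]c3ccc(O)cc23)c(OC)c(OC)c1-c1c[nH]c2cc(CC=C(C)C)ccc12 | target

**Step count**
Total: 5 steps (steps 1, 2 and 3 are parallel one-step fragment preparations). Longest linear sequence: 3 steps (for example step 2, step 4, step 5).

**Steps most likely to fail, with fallbacks**

Step 4 is the riskiest. The poly-anionic intermediates 10 and 11 may be poorly soluble, the second exchange may be incomplete, and mis-stoichiometry gives symmetrical by-products. The fallback is an iterative add–reduce sequence that never carries more than a dianion. It sets out from 5, which is lithiated to 9 and added to 8 as in operations a) and b), but the mixture is then quenched with aq. NH4Cl and the neutral mono-adduct 3-(4-bromo-2,3,5,6-tetramethoxyphenyl)-5-[(tert-butyldimethylsilyl)oxy]-3-hydroxyindolin-2-one F1 is isolated. Because no alkene is present yet, BH3·THF (THF, 0 → 65 °C, then MeOH and AcOH) reduces it by way of 3-(4-bromo-2,3,5,6-tetramethoxyphenyl)-5-[(tert-butyldimethylsilyl)oxy]indolin-3-ol F2 to 3-(4-bromo-2,3,5,6-tetramethoxyphenyl)-5-[(tert-butyldimethylsilyl)oxy]-1H-indole F3. n-BuLi (2.2 equiv, THF, −78 °C; N–H deprotonation then Br–Li exchange) gives lithium 5-[(tert-butyldimethylsilyl)oxy]-3-(4-lithio-2,3,5,6-tetramethoxyphenyl)indol-1-ide F4, which adds to 12 and after NH4Cl quench gives 3-[4-(5-[(tert-butyldimethylsilyl)oxy]-1H-indol-3-yl)-2,3,5,6-tetramethoxyphenyl]-3-hydroxy-6-(3-methylbut-2-en-1-yl)indolin-2-one F5. LiAlH4 (THF, 65 °C) then AcOH reduces this single dioxindole by way of 3-[4-(5-[(tert-butyldimethylsilyl)oxy]-1H-indol-3-yl)-2,3,5,6-tetramethoxyphenyl]-6-(3-methylbut-2-en-1-yl)indolin-3-ol F6, and the sequence comes back to the route at 15, which is desilylated as in step 5.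

Step 5 is next. Two hindered N-metalated lactams must be reduced at once, over-reduction to 3-arylindolines is possible, and LiAlH4 is used only because borane would hydroborate the prenyl group. The fallback postpones the alkene so that borane can do the reduction. It sets out from 1, which with NaH (THF, 0 °C) gives sodium 6-bromo-2,3-dioxoindolin-1-ide F7. This replaces 12 in operation d) of step 4 (addition to 11) and after NH4Cl quench gives 3-[4-(6-bromo-3-hydroxy-2-oxoindolin-3-yl)-2,3,5,6-tetramethoxyphenyl]-5-[(tert-butyldimethylsilyl)oxy]-3-hydroxyindolin-2-one F8. BH3·THF (0 → 65 °C, then MeOH and AcOH) reduces both lactams by way of 6-bromo-3-[4-(5-[(tert-butyldimethylsilyl)oxy]-3-hydroxyindolin-3-yl)-2,3,5,6-tetramethoxyphenyl]indolin-3-ol F9 to 6-bromo-3-[4-(5-[(tert-butyldimethylsilyl)oxy]-1H-indol-3-yl)-2,3,5,6-tetramethoxyphenyl]-1H-indole F10. Stille coupling of this bromide with 2 (Pd(PPh3)4, DMF, 90 °C) comes back to the route at 15. This fallback also avoids having the prenyl group present during any hydride step.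

Step 1 is the third risk. The prenylstannane may attack the very electrophilic C3 ketone of the free isatin through its γ-carbon, giving a reverse-prenyl carbinol, and some branched coupling product may form. The fallback inverts the roles of the coupling partners so that no nucleophilic allylmetal meets the ketone. It sets out from 1, which on Miyaura borylation (B2pin2, PdCl2(dppf), KOAc, dioxane, 90 °C) gives 6-(4,4,5,5-tetramethyl-1,3,2-dioxaborolan-2-yl)-1H-indole-2,3-dione F11. Allyl–aryl Suzuki coupling with 1-bromo-3-methylbut-2-ene (Pd(PPh3)4, K2CO3, THF/H2O, 60 °C, acidify on work-up) proceeds through an electrophilic π-allyl palladium species that couples at its unsubstituted terminus, and comes back to the route at 3.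

**Further compounds**
F1 | step 4 | 3-(4-bromo-2,3,5,6-tetramethoxyphenyl)-5-[(tert-butyldimethylsilyl)oxy]-3-hydroxyindolin-2-one (racemic) | COc1c(OC)c(C2(O)C(=O)Nc3ccc(O[Si](C)(C)C(C)(C)C)cc23)c(OC)c(OC)c1Br
F2 | step 4 | 3-(4-bromo-2,3,5,6-tetramethoxyphenyl)-5-[(tert-butyldimethylsilyl)oxy]indolin-3-ol (racemic) | COc1c(OC)c(C2(O)CNc3ccc(O[Si](C)(C)C(C)(C)C)cc23)c(OC)c(OC)c1Br
F3 | step 4 | 3-(4-bromo-2,3,5,6-tetramethoxyphenyl)-5-[(tert-butyldimethylsilyl)oxy]-1H-indole | COc1c(OC)c(-c2c[nH]c3ccc(O[Si](C)(C)C(C)(C)C)cc23)c(OC)c(OC)c1Br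
F4 | step 4 | lithium 5-[(tert-butyldimethylsilyl)oxy]-3-(4-lithio-2,3,5,6-tetramethoxyphenyl)indol-1-ide | [Li+].COc1c(OC)c(-c2c[n-]c3ccc(O[Si](C)(C)C(C)(C)C)cc23)c(OC)c(OC)c1[Li]
F5 | step 4 | 3-[4-(5-[(tert-butyldimethylsilyl)oxy]-1H-indol-3-yl)-2,3,5,6-tetramethoxyphenyl]-3-hydroxy-6-(3-methylbut-2-en-1-yl)indolin-2-one (racemic) | COc1c(OC)c(-c2c[nH]c3ccc(O[Si](C)(C)C(C)(C)C)cc23)c(OC)c(OC)c1C1(O)C(=O)Nc2cc(CC=C(C)C)ccc12
F6 | step 4 | 3-[4-(5-[(tert-butyldimethylsilyl)oxy]-1H-indol-3-yl)-2,3,5,6-tetramethoxyphenyl]-6-(3-methylbut-2-en-1-yl)indolin-3-ol (racemic) | COc1c(OC)c(-c2c[nH]c3ccc(O[Si](C)(C)C(C)(C)C)cc23)c(OC)c(OC)c1C1(O)CNc2cc(CC=C(C)C)ccc12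
F7 | step 5 | sodium 6-bromo-2,3-dioxoindolin-1-ide | [Na+].O=C1[N-]c2cc(Br)ccc2C1=O
F8 | step 5 | 3-[4-(6-bromo-3-hydroxy-2-oxoindolin-3-yl)-2,3,5,6-tetramethoxyphenyl]-5-[(tert-butyldimethylsilyl)oxy]-3-hydroxyindolin-2-one (diastereomer mixture) | COc1c(OC)c(C2(O)C(=O)Nc3ccc(O[Si](C)(C)C(C)(C)C)cc23)c(OC)c(OC)c1C1(O)C(=O)Nc2cc(Br)ccc12
F9 | step 5 | 6-bromo-3-[4-(5-[(tert-butyldimethylsilyl)oxy]-3-hydroxyindolin-3-yl)-2,3,5,6-tetramethoxyphenyl]indolin-3-ol (diastereomer mixture) | COc1c(OC)c(C2(O)CNc3ccc(O[Si](C)(C)C(C)(C)C)cc23)c(OC)c(OC)c1C1(O)CNc2cc(Br)ccc12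
F10 | step 5 | 6-bromo-3-[4-(5-[(tert-butyldimethylsilyl)oxy]-1H-indol-3-yl)-2,3,5,6-tetramethoxyphenyl]-1H-indole | COc1c(OC)c(-c2c[nH]c3ccc(O[Si](C)(C)C(C)(C)C)cc23)c(OC)c(OC)c1-c1c[nH]c2cc(Br)ccc12
F11 | step 1 | 6-(4,4,5,5-tetramethyl-1,3,2-dioxaborolan-2-yl)-1H-indole-2,3-dione | CC1(C)OB(OC1(C)C)c1ccc2c(c1)NC(=O)C2=O
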